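Wednesday's run, charged with 0.54 M of starting material against Sunday's 0.80 M, had made 0.267 M of target at its first reading (1.50 h), and Sunday's run 0.260 M at its own (1.33 h). So the early rate shows little dependence on the charge of starting material.

all flasks: reagent 1.04 M; free catalyst 0.40 mM

| charge | starting material | remark | time |
|---|---|---|---|
| Sunday's | 0.80 M | the very flask that is asked about, followed so far |  |
| Wednesday's | 0.54 M | run made earlier |  |
| flask | 0.80 M |  | 30 h |

- Sunday's (time / h: target / %): 1.33: 32.5; 2.50: 42.3; 4.00: 47.9; 6.00: 49.4; 10.0: 50.6; 20.0: 50.3
- Wednesday's (time / h: target / %): 1.50: 49.4; 3.00: 62.7; 5.00: 67.4; 8.00: 69.1; 12.0: 69.8; 20.0: 69.2

(standard deviation of a reading: 0.5 percentage points)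

- north-west: change nothing and wait 30 h more
- east: at 30 h add reagent, 50.0% of the amount charged, then wait 30 h
- west: at 30 h take out 90% of the target then present, then wait 30 h
- south: at 30 h add free catalyst, 100% of the amount charged, then wait 30 h

- in percentages every species weighs as the starting material in it: one homo dimer counts as two
- removed target is counted in
- reactions considered so far: starting material + reagent + free catalyst -> target + free catalyst; 2 starting material -> homo dimer; free catalyst -> spent catalyst
- additions bring no volume worth counting

- target, in percent of the starting material first charged, at 30 h
- which option adds most target ("none" when 2 percentage points or less is all one gets) (north-west / east / west / south / none)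
- target present, with what was taken out counted in, in percent of the starting material first charged, after north-west
- target present, with what was taken out counted in, in percent of the starting material first charged, after east

The ledger of Sunday's flask is kept in molarity, with starting material as the limiting reagent by charge:

Starting material charged: 0.80 M
Entered as target at 20.0 h: 0.402 M
Open entry, starting material or homo dimer, unread: 0.398 M
Reagent left of 1.04 M: 0.638 M

Target reads 50.6% at 10.0 h and 50.3% at 20.0 h, yet reagent remains. If the open entry is starting material, neither charge has run out, and the free catalyst is what to watch. Suppose reagent falls at a rate proportional to reagent and free catalyst, with starting material not entering. Then, at a fixed catalyst charge and with free catalyst decaying by itself, the logarithm below depends on neither the reagent charge nor the starting-material charge: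

L = ln(reagent charged / reagent left) = 0.489 on Sunday, 0.445 on Wednesday

L is the catalyst's reach: the logarithm of the reagent ratio that a catalyst charge achieves before target stops. Sunday's reading of L stands 0.0440 above Wednesday's, so the supposition is a rough one. The reckoning made here commits to a flat target, 50.3% at 30 h.

The forecast gives 50.4% at 30 h, 50.4% after north-west, 50.7% after east, and south as the best option: “Fresh catalyst should restart it if starting material survives”.

    starting material + reagent + free catalyst → target + free catalyst, rate k1*[starting material]*[reagent]*[free catalyst]/(1 + ([starting material]/sat1)) (0.0650 M, k = 230 M⁻² min⁻¹)
    2 starting material → homo dimer (k = 1.80 × 10⁻⁵ M⁻¹ min⁻¹)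
    free catalyst → spent catalyst (k = 0.0110 min⁻¹)

The flask gives 50.1% at 30 h, 50.1% after north-west and 50.1% after east, while south adds 28 percentage points. Free catalyst has a half-life of 1.1 h by its own decay, shorter than the 3.8 h half-life of reagent by the target step at 0.856 h. The answer at 30 h moves 5 points away from this flask's in a repeat charged with 0.932 M or 1.15 M of reagent, and there the forecast's 50.4% no longer describes the flask. Carried to south on this flask, a second charge of free catalyst with the same reach L reckons a further 30.8% of the starting material charged, and the flask gains 28 points. Applied to a neighbour charged with 0.42 M of reagent, L reckons 20.3% of target, and that neighbour gives 20.6%.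

The earlier runs and the new flask were generated by integration for substances that don't exist, noise included.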